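With the chain numbered from benzylic C1 to methyl C8, atoms C2–C6 and the syn C3/C5 oxygens are a cyclopentene ring cut open. Joining C2 to C6 gives meso cis-cyclopent-4-ene-1,3-diol, and aryl–C1 plus C7–C8 are the two ends of the isoeugenol double bond. The route rests on that disconnection. A chiral molybdenum alkylidene opens the C2=C6 alkene of the diol, held as its strained phenylboronate-bridged bicycle (2,4-dioxa-3-borabicyclo[3.2.1]oct-6-ene). It inserts silyl-protected isoeugenol, forming C1=C2 and C6=C7, and so sets the whole carbon skeleton and the absolute configuration at once. Hydrogenation, boron removal, acetylation and desilylation complete the synthesis.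

Key step: step 3

Assumption: the sense of induction of the chiral catalyst on this new substrate class cannot be derived safely from models, so the route is written for the ligand antipode that gives the (4R,6S)-diene. Both antipodes of the biphenol ligand are available, and one calibration run carried through to the final product (chiral HPLC, sign of rotation) settles the choice.

Remark on stereochemistry: the target is (3S,5R), the syn series. Only in the diene do the descriptors read (4R,6S), because each alkenyl arm outranks the ring CH2. Nothing changes in space, and no C–O bond at C3 or C5 is ever broken.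

Remark on design: both metathesis partners are kept free of O–H groups and of terminal =CH2 groups. The boron p orbital also lowers the donor strength of the allylic oxygens toward Mo. Boron is later removed with neutral, not alkaline, peroxide because the aryl silyl ether is base-labile.

Step 1
Reactants: 1 cis-cyclopent-4-ene-1,3-diol (meso, 1R,3S); 2 phenylboronic acid
Product: 3 (1R,5S)-3-phenyl-2,4-dioxa-3-borabicyclo[3.2.1]oct-6-ene (meso; O–B(Ph)–O is the three-atom bridge, CH=CH the two-atom bridge, CH2 the one-atom bridge)
Conditions: 4 Å MS, CH2Cl2, rt; filter; bulb-to-bulb distillation under high vacuum; kept under N2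
Reagents that add atoms: none
Why: Boronic ester condensation, in which a cis-1,3-diol on a five-membered ring spans trigonal boron just as the 9,11-diol of F-type prostaglandins forms cyclic boronates; water removal drives the equilibrium, distillation cracks oligomers to the volatile monomer, and both C–O bonds stay intact so the cis (meso) relation is kept.

Step 2
Reactants: 4 (E)-isoeugenol, 2-methoxy-4-[(E)-prop-1-enyl]phenol
Product: 5 tert-butyl{2-methoxy-4-[(E)-prop-1-enyl]phenoxy}dimethylsilane
Conditions: TBSCl (1.1 equiv), imidazole (2 equiv), DMF, rt; distilled from CaH2 before use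
Reagents that add atoms: tert-butyldimethylsilyl chloride (TBSCl), CC(C)(C)[Si](C)(C)Cl
Why: Imidazole-promoted O-silylation of a phenol leaves the alkene untouched and removes the acidic OH that would protonate the Mo alkylidene, and any minor Z isomer is harmless because it carries the same two alkylidene halves.

Step 3
Reactants: 3 (1R,5S)-3-phenyl-2,4-dioxa-3-borabicyclo[3.2.1]oct-6-ene; 5 tert-butyl{2-methoxy-4-[(E)-prop-1-enyl]phenoxy}dimethylsilane
Product: 6 (4R,6S)-4-[(E)-2-(4-tert-butyldimethylsilyloxy-3-methoxyphenyl)ethenyl]-2-phenyl-6-[(E)-prop-1-enyl]-1,3,2-dioxaborinane (cis; alkenes drawn E, geometry immaterial)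
Conditions: 5 (3 equiv), enantiopure Mo(=N-2,6-i-Pr2C6H3)(=CHCMe2Ph)(3,3'-di-t-Bu-5,5',6,6'-Me4-biphenyl-2,2'-diolate) (5 mol %, antipode per the assumption), C6H6, 22→50 °C, N2; 3 added over 2 h; excess 5 recovered
Reagents that add atoms: none
Why: Proposed new method: 5 converts the Mo neophylidene into the conjugated arylidene, which adds by [2+2] to the exo face (the side of the CH2 bridge) of the strained C2=C6 alkene of 3, and cycloreversion cuts the carbocycle, forming C1=C2 and leaving Mo on C6. This branched alkylidene should take up 5 with the methyl-bearing carbon at the crowded Cβ of the metallacyclobutane and the aryl-bearing carbon on Mo, so that cycloreversion forms C6=C7 and returns the arylidene; no ring is closed, the dioxaborinane of 6 being the former O–B–O bridge plus C3–C5. The closest known reaction type is catalytic enantioselective ring-opening/cross-metathesis of norbornenes and 8-oxabicyclo[3.2.1]oct-6-enes with styrenes, which likewise propagates through a benzylidene, whereas a boron-bridged cyclopentene and the ordered transfer of both halves of an unsymmetrical internal alkene are untested. C3 and C5 are carried in from 1 with their syn relation and only become non-equivalent here, their absolute sense (4R,6S in 6) being set by the chiral biphenolate, which decides which enantiotopic alkene carbon bonds to the arylidene carbon. The step needs end-selectivity, and this is self-correcting, because a stray ethylidene opens 3 and is capped in the same sense to give the meso bis(propenyl) compound and the arylidene again, so leakage should cost material and not enantiopurity. Strain release and the diequatorial conformer of 6 oppose ring-closing reversal, slow addition of 3 to excess 5 disfavours oligomerisation, the absence of terminal alkenes avoids fragile methylidenes, and alkene geometry is irrelevant since both C=C bonds are hydrogenated in step 4.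

Step 4
Reactants: 6 (4R,6S)-4-[(E)-2-(4-tert-butyldimethylsilyloxy-3-methoxyphenyl)ethenyl]-2-phenyl-6-[(E)-prop-1-enyl]-1,3,2-dioxaborinane
Product: 8 (3S,5R)-1-[4-(tert-butyldimethylsilyloxy)-3-methoxyphenyl]octane-3,5-diol, via saturated boronate 7 (not isolated)
Conditions: H2 (1 atm), 5% Rh/Al2O3, EtOAc, rt, stopped after uptake of 2 equiv; filter; then 30% aq H2O2, pH 7 phosphate buffer, 0 °C→rt
Reagents that add atoms: none
Why: Heterogeneous catalytic hydrogenation over rhodium, a metal with little tendency toward allylic C–O cleavage, saturates both 1,2-disubstituted alkenes without touching C3 or C5, and neutral peroxide then oxidises the B–phenyl bond (boronate oxidation) so that the borate hydrolyses irreversibly to the syn-diol while the aryl silyl ether survives.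

Step 5
Reactants: 8 (3S,5R)-1-[4-(tert-butyldimethylsilyloxy)-3-methoxyphenyl]octane-3,5-diol
Product: 9 (3S,5R)-1-[4-(tert-butyldimethylsilyloxy)-3-methoxyphenyl]octane-3,5-diyl diacetate
Conditions: Ac2O (3 equiv), pyridine, DMAP (5 mol %), CH2Cl2, 0 °C→rt
Reagents that add atoms: acetic anhydride, CC(=O)OC(C)=O
Why: DMAP-catalysed acylation of two unhindered secondary alcohols takes place at oxygen, so C3 and C5 keep their configuration, and the aryl silyl ether is inert to these conditions.

Step 6
Reactants: 9 (3S,5R)-1-[4-(tert-butyldimethylsilyloxy)-3-methoxyphenyl]octane-3,5-diyl diacetate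
Product: 10 (3S,5R)-1-(4-hydroxy-3-methoxyphenyl)octane-3,5-diyl diacetate (target, CNP0240815.1)
Conditions: TBAF (1.1 equiv), AcOH (1.3 equiv), THF, 0 °C
Reagents that add atoms: none
Why: Fluoride-mediated desilylation is fastest for aryl silyl ethers, and the acetic acid buffer protonates the phenoxide at once so that neither secondary acetate is cleaved or migrates.

Compound list
1 | cis-cyclopent-4-ene-1,3-diol (meso) | O[C@H]1C[C@@H](O)C=C1 | starting material
2 | phenylboronic acid | OB(O)c1ccccc1 | starting material
3 | (1R,5S)-3-phenyl-2,4-dioxa-3-borabicyclo[3.2.1]oct-6-ene (meso) | C1=C[C@@H]2C[C@H]1OB(c3ccccc3)O2 | intermediate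
4 | (E)-isoeugenol | C/C=C/c1ccc(O)c(OC)c1 | starting material
5 | tert-butyl{2-methoxy-4-[(E)-prop-1-enyl]phenoxy}dimethylsilane | C/C=C/c1ccc(O[Si](C)(C)C(C)(C)C)c(OC)c1 | intermediate
6 | (4R,6S)-4-[(E)-2-(4-tert-butyldimethylsilyloxy-3-methoxyphenyl)ethenyl]-2-phenyl-6-[(E)-prop-1-enyl]-1,3,2-dioxaborinane | C/C=C/[C@@H]1C[C@H](/C=C/c2ccc(O[Si](C)(C)C(C)(C)C)c(OC)c2)OB(c2ccccc2)O1 | intermediate
7 | (4S,6R)-4-[2-(4-tert-butyldimethylsilyloxy-3-methoxyphenyl)ethyl]-2-phenyl-6-propyl-1,3,2-dioxaborinane | CCC[C@@H]1C[C@H](CCc2ccc(O[Si](C)(C)C(C)(C)C)c(OC)c2)OB(c2ccccc2)O1 | intermediate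
8 | (3S,5R)-1-[4-(tert-butyldimethylsilyloxy)-3-methoxyphenyl]octane-3,5-diol | CCC[C@H](C[C@H](CCc1ccc(O[Si](C)(C)C(C)(C)C)c(OC)c1)O)O | intermediate
9 | (3S,5R)-1-[4-(tert-butyldimethylsilyloxy)-3-methoxyphenyl]octane-3,5-diyl diacetate | CCC[C@H](C[C@H](CCc1ccc(O[Si](C)(C)C(C)(C)C)c(OC)c1)OC(C)=O)OC(C)=O | intermediate
10 | (3S,5R)-1-(4-hydroxy-3-methoxyphenyl)octane-3,5-diyl diacetate | CCC[C@H](C[C@H](CCc1ccc(O)c(OC)c1)OC(C)=O)OC(C)=O | target

Total step count: 6
Longest linear sequence: 5 steps (steps 1, 3, 4, 5, 6)

Steps most likely to fail

Step 3 (bears the label). Three things may go wrong.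
- The ring-opened alkylidene may take up the internal alkene more slowly than it attacks further bicycle, which leads to oligomerisation.
- The two halves of 5 may be delivered without order.
- The discrimination between the enantiotopic alkene carbons may be weak.

The fallback splits the single insertion into two metatheses of known type and sets out from 3. Commercial 2-methoxy-4-vinylphenol is silylated (TBSCl, imidazole) to tert-butyl(2-methoxy-4-vinylphenoxy)dimethylsilane F1. Enantioselective ring-opening/cross-metathesis of 3 with this terminal aryl alkene is the established styrene version of the reaction on bicyclo[3.2.1]oct-6-ene frames. It should give the styryl vinyl dioxaborinane F2. Cross-metathesis of the terminal vinyl group with excess (Z)-2-butene, using (H2IMes)Cl2Ru(=CH-2-i-PrO-C6H4) in CH2Cl2, caps it as the propenyl group, and the fallback comes back to the route at 6.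

Step 1. The condensation may stop at open-chain or oligomeric boronates because closing the bridge costs strain. The bridge may also hydrolyse on handling and release O–H compounds that destroy the catalyst of step 3. The fallback replaces boron by silicon and sets out from 1.
- t-Bu2Si(OTf)2 and 2,6-lutidine in CH2Cl2 at 0 °C should give the hydrolytically robust, chromatographable silylene-bridged bicycle F3.
- The conditions of step 3 with 5 should open it to the dialkenyl dioxasilinane F4.
- H2 over Rh/Al2O3 should give the saturated dioxasilinane F5.
- HF·pyridine with added pyridine in THF at 0 °C cleaves the dialkoxysilane. The aryl silyl ether resists acidic fluoride better than basic fluoride and should persist.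

The fallback comes back to the route at 8.

Step 4. Hydrogenolysis of the cinnamyl-type C3–O bond, slow reduction of an arene on rhodium, or incomplete saturation of the branched alkenes may occur. The fallback sets out from 6 and replaces surface hydrogenation by metal-free concerted hydrogen transfer from diimide, generated from 2-nitrobenzenesulfonyl hydrazide and Et3N in CH2Cl2 at rt. Diimide cannot cleave C–O bonds or reduce arenes. The fallback comes back to the route at 7, which is oxidised to 8 as in step 4. It makes no compound outside the list (entry F0).

Further compounds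
F1 | step 3 | tert-butyl(2-methoxy-4-vinylphenoxy)dimethylsilane | C=Cc1ccc(O[Si](C)(C)C(C)(C)C)c(OC)c1
F2 | step 3 | (4R,6S)-4-[(E)-2-(4-tert-butyldimethylsilyloxy-3-methoxyphenyl)ethenyl]-6-ethenyl-2-phenyl-1,3,2-dioxaborinane | C=C[C@@H]1C[C@H](/C=C/c2ccc(O[Si](C)(C)C(C)(C)C)c(OC)c2)OB(c2ccccc2)O1
F3 | step 1 | (1R,5S)-3,3-di-tert-butyl-2,4-dioxa-3-silabicyclo[3.2.1]oct-6-ene (meso) | C1=C[C@@H]2C[C@H]1O[Si](C(C)(C)C)(C(C)(C)C)O2
F4 | step 1 | (4R,6S)-2,2-di-tert-butyl-4-[(E)-2-(4-tert-butyldimethylsilyloxy-3-methoxyphenyl)ethenyl]-6-[(E)-prop-1-enyl]-1,3,2-dioxasilinane | C/C=C/[C@@H]1C[C@H](/C=C/c2ccc(O[Si](C)(C)C(C)(C)C)c(OC)c2)O[Si](C(C)(C)C)(C(C)(C)C)O1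
F5 | step 1 | (4S,6R)-2,2-di-tert-butyl-4-[2-(4-tert-butyldimethylsilyloxy-3-methoxyphenyl)ethyl]-6-propyl-1,3,2-dioxasilinane | CCC[C@@H]1C[C@H](CCc2ccc(O[Si](C)(C)C(C)(C)C)c(OC)c2)O[Si](C(C)(C)C)(C(C)(C)C)O1
F0 | step 4 | none | none
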